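**Retrosynthetic overview**
- The target comes from its primary allylic alcohol (Appel bromination last); both C–Cl bonds are made one at a time by SN2 inversion of equatorial allylic alcohols.
- The (Z)-2-hydroxyethylidene unit comes from iBu2AlH opening of a fused butenolide made by intramolecular Horner–Wadsworth–Emmons reaction; the lactone ring fixes the alkene geometry.
- The butenolide comes from (S)-4-bromo-3,3-dimethylcyclohexanone by two α-oxygenations (proline aminoxylation, then enolate hydroxylation).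
- The bromo ketone comes from ozonolysis of a methylenecyclohexane, itself formed by cationic cyclisation of an acyclic bromohydrin allylsilane; a 1,2-bromine shift turns the carbinol centre into the C–Br centre.
- The bromohydrin comes from enzymatic reduction of an achiral α-bromo keto ester. Ring order: the cyclohexane is the only carbocycle formed (step 5); the γ-lactone and the butenolide are temporary.

Assumption: the (R)-selective ketoreductase of step 3 is taken from a commercial screening panel; all numbered starting materials are commercial and achiral.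

**Step 1**
Reactants: 1 ethyl 4-chloro-4-oxobutanoate; 2 isopropylmagnesium chloride
Product: 3 ethyl 5-methyl-4-oxohexanoate
Conditions: 2 (1.05 equiv), CuBr·SMe2 (5 mol %), THF, −78 °C
Reagents that add atoms: none
Why: Copper-catalysed acylation of a Grignard reagent by an acid chloride stops at the ketone and leaves the ester untouched at −78 °C.

**Step 2**
Reactants: 3 ethyl 5-methyl-4-oxohexanoate
Product: 4 ethyl 5-bromo-5-methyl-4-oxohexanoate
Conditions: Br2 (1.0 equiv), AcOH, 15–20 °C
Reagents that add atoms: bromine BrBr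
Why: Acid-catalysed α-bromination of a ketone goes through the more substituted enol, so bromine enters at the tertiary isopropyl carbon; the product is still achiral.

**Step 3**
Reactants: 4 ethyl 5-bromo-5-methyl-4-oxohexanoate
Product: 6 (5R)-5-(2-bromopropan-2-yl)oxolan-2-one, via bromohydrin ester 5 (not isolated)
Conditions: (R)-selective ketoreductase (NADPH-dependent), NADP+ (cat.), iPrOH, phosphate buffer pH 7.0/MTBE (1:3), 30 °C; then TsOH·H2O (cat.), CH2Cl2, 20 °C
Reagents that add atoms: none
Why: Ketoreductase-catalysed asymmetric carbonyl reduction delivers hydride to one enantiotopic face and sets the first stereocentre as (R); acid-catalysed lactonisation then masks the carbinol and keeps the tertiary bromide away from water.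

**Step 4**
Reactants: 6 (5R)-5-(2-bromopropan-2-yl)oxolan-2-one; 7 (trimethylsilyl)methylmagnesium chloride
Product: 9 (3R)-2-bromo-2-methyl-6-[(trimethylsilyl)methyl]hept-6-en-3-ol, via bis-silyl diol 8 (not isolated)
Conditions: 7 (3 equiv), CeCl3 (3 equiv), THF, −78 → −20 °C; AcOH, −78 °C; then SiO2, CH2Cl2, 20 °C
Reagents that add atoms: none
Why: Organocerium double addition to the lactone carbonyl followed by Peterson elimination gives the 2-substituted allylsilane; the low temperature and cold acidic quench keep the liberated alkoxide from closing onto the tertiary bromide, and the carbinol centre is not touched.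

**Step 5**
Reactants: 9 (3R)-2-bromo-2-methyl-6-[(trimethylsilyl)methyl]hept-6-en-3-ol
Product: 11 (4S)-4-bromo-3,3-dimethyl-1-methylidenecyclohexane, via triflate 10 (not isolated)
Conditions: Tf2O (1.1 equiv), 2,6-di-tert-butyl-4-methylpyridine (2.5 equiv), CH2Cl2 (0.01 M), −78 → −30 °C
Reagents that add atoms: none
Why: Triflation triggers anchimerically assisted ionisation in which the neighbouring tertiary bromine displaces triflate from the rear (1,2-bromine shift through a bromonium ion, inversion), and the allylsilane captures the tertiary terminus in a chair-like cation–olefin cyclisation, so the (R)-carbinol becomes the (S)-C–Br centre.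

**Step 6**
Reactants: 11 (4S)-4-bromo-3,3-dimethyl-1-methylidenecyclohexane
Product: 12 (4S)-4-bromo-3,3-dimethylcyclohexan-1-one
Conditions: O3, CH2Cl2/MeOH, −78 °C; then Me2S, −78 → 20 °C
Reagents that add atoms: ozone [O-][O+]=O
Why: Ozonolysis with reductive work-up cleaves the exocyclic 1,1-disubstituted alkene to the ketone and does not affect the secondary bromide.

**Step 7**
Reactants: 12 (4S)-4-bromo-3,3-dimethylcyclohexan-1-one
Product: 13 (2R,4S)-4-bromo-5,5-dimethyl-2-[(phenylamino)oxy]cyclohexan-1-one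
Conditions: PhNO (1.1 equiv, slow addition), L-proline (20 mol %), DMF, 0 °C
Reagents that add atoms: nitrosobenzene O=Nc1ccccc1
Why: Proline-catalysed α-aminoxylation (O-selective nitroso aldol) proceeds through the enamine on the side away from the gem-dimethyl group, and L-proline is expected to control the face and give the (R)-C–O centre, cis to bromine.

**Step 8**
Reactants: 13 (2R,4S)-4-bromo-5,5-dimethyl-2-[(phenylamino)oxy]cyclohexan-1-one
Product: 14 (2R,4S)-4-bromo-2-hydroxy-5,5-dimethylcyclohexan-1-one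
Conditions: CuSO4·5H2O (0.3 equiv), MeOH, 0 °C
Reagents that add atoms: none
Why: Copper-catalysed N–O bond cleavage frees the α-hydroxy ketone under near-neutral conditions without epimerising the new centre.

**Step 9**
Reactants: 14 (2R,4S)-4-bromo-2-hydroxy-5,5-dimethylcyclohexan-1-one
Product: 15 (2R,4S)-4-bromo-2-[(tert-butyldimethylsilyl)oxy]-5,5-dimethylcyclohexan-1-one
Conditions: TBSOTf, 2,6-lutidine, CH2Cl2, −78 °C
Reagents that add atoms: tert-butyldimethylsilyl trifluoromethanesulfonate CC(C)(C)[Si](C)(C)OS(=O)(=O)C(F)(F)F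
Why: Low-temperature silylation protects the α-hydroxyl without enolising the ketone.

**Step 10**
Reactants: 15 (2R,4S)-4-bromo-2-[(tert-butyldimethylsilyl)oxy]-5,5-dimethylcyclohexan-1-one
Product: 16 (2R,4S,6R)-4-bromo-6-[(tert-butyldimethylsilyl)oxy]-2-hydroxy-3,3-dimethylcyclohexan-1-one
Conditions: NaN(SiMe3)2 (1.1 equiv), THF, −78 °C; then 3-phenyl-2-(phenylsulfonyl)oxaziridine, −78 °C; AcOH
Reagents that add atoms: 3-phenyl-2-(phenylsulfonyl)oxaziridine O=S(=O)(N1OC1c1ccccc1)c1ccccc1
Why: Kinetic deprotonation should take the CH2 proton rather than the shielded α-silyloxy methine, and Davis oxidation of that enolate by axial attack gives the α'-hydroxy ketone; this carbinol centre is reset in step 12, so its configuration here is not critical.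

**Step 11**
Reactants: 16 (2R,4S,6R)-4-bromo-6-[(tert-butyldimethylsilyl)oxy]-2-hydroxy-3,3-dimethylcyclohexan-1-one; 17 diethylphosphonoacetic acid
Product: 18 (1R,3S,5R)-3-bromo-5-[(tert-butyldimethylsilyl)oxy]-2,2-dimethyl-6-oxocyclohexyl 2-(diethoxyphosphoryl)acetate
Conditions: 17, DCC, DMAP (cat.), CH2Cl2, 0 → 20 °C
Reagents that add atoms: none
Why: Steglich esterification acylates the free α'-hydroxyl and installs the phosphonate tether next to the ketone.

**Step 12**
Reactants: 18 (1R,3S,5R)-3-bromo-5-[(tert-butyldimethylsilyl)oxy]-2,2-dimethyl-6-oxocyclohexyl 2-(diethoxyphosphoryl)acetate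
Product: 20 (4R,6S,7aR)-6-bromo-4-[(tert-butyldimethylsilyl)oxy]-7,7-dimethyl-5,6,7,7a-tetrahydro-1-benzofuran-2(4H)-one, via kinetic butenolide 19 (not isolated)
Conditions: LiCl, iPr2NEt, MeCN, 0 → 20 °C; then DBU (0.3 equiv), 20 °C
Reagents that add atoms: none
Why: Intramolecular Horner–Wadsworth–Emmons olefination closes the butenolide, which forces the carboxyl carbon cis to the oxygenated ring carbon; DBU then epimerises the γ-carbon through the 2-oxidofuran to the epimer in which Br, OTBS and the lactone C–O bond are all equatorial.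

**Step 13**
Reactants: 20 (4R,6S,7aR)-6-bromo-4-[(tert-butyldimethylsilyl)oxy]-7,7-dimethyl-5,6,7,7a-tetrahydro-1-benzofuran-2(4H)-one
Product: 21 (1R,3S,5R,6E)-3-bromo-5-[(tert-butyldimethylsilyl)oxy]-6-(2-hydroxyethylidene)-2,2-dimethylcyclohexan-1-ol
Conditions: iBu2AlH (4 equiv), CH2Cl2, −78 → 0 °C; Rochelle salt (KNaC4H4O6) work-up
Reagents that add atoms: none
Why: 1,2-Reduction of the unsaturated lactone through the lactol gives the ene-1,4-diol with the alkene geometry carried over from the ring (CH2OH cis to the carbinol carbon).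

**Step 14**
Reactants: 21 (1R,3S,5R,6E)-3-bromo-5-[(tert-butyldimethylsilyl)oxy]-6-(2-hydroxyethylidene)-2,2-dimethylcyclohexan-1-ol
Product: 22 (2E)-2-[(2R,4S,6R)-4-bromo-6-[(tert-butyldimethylsilyl)oxy]-2-hydroxy-3,3-dimethylcyclohexylidene]ethyl acetate
Conditions: lipase (Candida antarctica lipase B, immobilised), vinyl acetate (3 equiv), MTBE, 30 °C
Reagents that add atoms: vinyl acetate CC(=O)OC=C
Why: Lipase-catalysed irreversible transesterification acylates only the primary allylic hydroxyl and leaves the hindered secondary allylic alcohol free for chlorination.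

**Step 15**
Reactants: 22 (2E)-2-[(2R,4S,6R)-4-bromo-6-[(tert-butyldimethylsilyl)oxy]-2-hydroxy-3,3-dimethylcyclohexylidene]ethyl acetate
Product: 23 (2Z)-2-[(2S,4S,6R)-4-bromo-6-[(tert-butyldimethylsilyl)oxy]-2-chloro-3,3-dimethylcyclohexylidene]ethyl acetate
Conditions: PPh3 (1.5 equiv), N-chlorosuccinimide (1.5 equiv), THF, 0 → 20 °C
Reagents that add atoms: N-chlorosuccinimide O=C1CCC(=O)N1Cl
Why: Appel-type chlorination through the alkoxyphosphonium salt is an SN2 displacement with inversion, helped by allylic activation and relief of allylic 1,3-strain, turning the equatorial alcohol into the axial (S)-chloride.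

**Step 16**
Reactants: 23 (2Z)-2-[(2S,4S,6R)-4-bromo-6-[(tert-butyldimethylsilyl)oxy]-2-chloro-3,3-dimethylcyclohexylidene]ethyl acetate
Product: 24 (2Z)-2-[(2S,4S,6R)-4-bromo-2-chloro-6-hydroxy-3,3-dimethylcyclohexylidene]ethyl acetate
Conditions: HF·pyridine, THF/pyridine, 0 → 20 °C
Reagents that add atoms: none
Why: Buffered fluoride desilylation frees the second allylic alcohol without touching the acetate or the halides.

**Step 17**
Reactants: 24 (2Z)-2-[(2S,4S,6R)-4-bromo-2-chloro-6-hydroxy-3,3-dimethylcyclohexylidene]ethyl acetate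
Product: 25 (2Z)-2-[(2S,4S,6S)-4-bromo-2,6-dichloro-3,3-dimethylcyclohexylidene]ethyl acetate
Conditions: PPh3 (1.5 equiv), N-chlorosuccinimide (1.5 equiv), THF, 0 → 20 °C
Reagents that add atoms: N-chlorosuccinimide O=C1CCC(=O)N1Cl
Why: A second Appel-type SN2 chlorination at the unhindered allylic carbinol inverts the (R)-alcohol to the (S)-chloride, cis to the first chlorine and trans to bromine.

**Step 18**
Reactants: 25 (2Z)-2-[(2S,4S,6S)-4-bromo-2,6-dichloro-3,3-dimethylcyclohexylidene]ethyl acetate
Product: 26 (2Z)-2-[(2S,4S,6S)-4-bromo-2,6-dichloro-3,3-dimethylcyclohexylidene]ethan-1-ol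
Conditions: lipase (Candida antarctica lipase B, immobilised), n-BuOH (5 equiv), MTBE, 30 °C
Reagents that add atoms: none
Why: Lipase-catalysed alcoholysis removes the primary acetate under neutral, anhydrous conditions, which avoids the substitution or elimination of the allylic chlorides that basic methanolysis would risk.

**Step 19**
Reactants: 26 (2Z)-2-[(2S,4S,6S)-4-bromo-2,6-dichloro-3,3-dimethylcyclohexylidene]ethan-1-ol
Product: 27 (1S,3S,4Z,5S)-1-bromo-4-(2-bromoethylidene)-3,5-dichloro-2,2-dimethylcyclohexane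
Conditions: CBr4 (1.2 equiv), PPh3 (1.2 equiv), CH2Cl2, 0 °C, short reaction time
Reagents that add atoms: carbon tetrabromide BrC(Br)(Br)Br
Why: Appel bromination of the primary allylic alcohol is fast at 0 °C and creates no stereocentre, so it is done last to keep the bromide away from chloride sources.

**Compound list**
1 | ethyl 4-chloro-4-oxobutanoate | CCOC(=O)CCC(Cl)=O | starting material
2 | isopropylmagnesium chloride | CC(C)[Mg]Cl | starting material
3 | ethyl 5-methyl-4-oxohexanoate | CCOC(=O)CCC(=O)C(C)C | intermediate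
4 | ethyl 5-bromo-5-methyl-4-oxohexanoate | CCOC(=O)CCC(=O)C(C)(C)Br | intermediate
5 | ethyl (4R)-5-bromo-4-hydroxy-5-methylhexanoate | CCOC(=O)CC[C@@H](O)C(C)(C)Br | intermediate
6 | (5R)-5-(2-bromopropan-2-yl)oxolan-2-one | O=C1CC[C@H](C(C)(C)Br)O1 | intermediate
7 | (trimethylsilyl)methylmagnesium chloride | C[Si](C)(C)C[Mg]Cl | starting material
8 | (5R)-6-bromo-6-methyl-1-(trimethylsilyl)-2-[(trimethylsilyl)methyl]heptane-2,5-diol | C[Si](C)(C)CC(O)(C[Si](C)(C)C)CC[C@@H](O)C(C)(C)Br | intermediate
9 | (3R)-2-bromo-2-methyl-6-[(trimethylsilyl)methyl]hept-6-en-3-ol | C[Si](C)(C)CC(=C)CC[C@@H](O)C(C)(C)Br | intermediate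
10 | (3R)-2-bromo-2-methyl-6-[(trimethylsilyl)methyl]hept-6-en-3-yl trifluoromethanesulfonate | C[Si](C)(C)CC(=C)CC[C@@H](OS(=O)(=O)C(F)(F)F)C(C)(C)Br | intermediate
11 | (4S)-4-bromo-3,3-dimethyl-1-methylidenecyclohexane | CC1(C)[C@@H](Br)CCC(=C)C1 | intermediate
12 | (4S)-4-bromo-3,3-dimethylcyclohexan-1-one | CC1(C)[C@@H](Br)CCC(=O)C1 | intermediate
13 | (2R,4S)-4-bromo-5,5-dimethyl-2-[(phenylamino)oxy]cyclohexan-1-one | CC1(C)[C@@H](Br)C[C@@H](ONc2ccccc2)C(=O)C1 | intermediate
14 | (2R,4S)-4-bromo-2-hydroxy-5,5-dimethylcyclohexan-1-one | CC1(C)[C@@H](Br)C[C@@H](O)C(=O)C1 | intermediate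
15 | (2R,4S)-4-bromo-2-[(tert-butyldimethylsilyl)oxy]-5,5-dimethylcyclohexan-1-one | CC1(C)[C@@H](Br)C[C@@H](O[Si](C)(C)C(C)(C)C)C(=O)C1 | intermediate
16 | (2R,4S,6R)-4-bromo-6-[(tert-butyldimethylsilyl)oxy]-2-hydroxy-3,3-dimethylcyclohexan-1-one | CC1(C)[C@@H](Br)C[C@@H](O[Si](C)(C)C(C)(C)C)C(=O)[C@@H]1O | intermediate
17 | diethylphosphonoacetic acid | OC(=O)CP(=O)(OCC)OCC | starting material
18 | (1R,3S,5R)-3-bromo-5-[(tert-butyldimethylsilyl)oxy]-2,2-dimethyl-6-oxocyclohexyl 2-(diethoxyphosphoryl)acetate | CC1(C)[C@@H](Br)C[C@@H](O[Si](C)(C)C(C)(C)C)C(=O)[C@@H]1OC(=O)CP(=O)(OCC)OCC | intermediate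
19 | (4R,6S,7aS)-6-bromo-4-[(tert-butyldimethylsilyl)oxy]-7,7-dimethyl-5,6,7,7a-tetrahydro-1-benzofuran-2(4H)-one | CC1(C)[C@@H](Br)C[C@@H](O[Si](C)(C)C(C)(C)C)C2=CC(=O)O[C@H]12 | intermediate
20 | (4R,6S,7aR)-6-bromo-4-[(tert-butyldimethylsilyl)oxy]-7,7-dimethyl-5,6,7,7a-tetrahydro-1-benzofuran-2(4H)-one | CC1(C)[C@@H](Br)C[C@@H](O[Si](C)(C)C(C)(C)C)C2=CC(=O)O[C@@H]12 | intermediate
21 | (1R,3S,5R,6E)-3-bromo-5-[(tert-butyldimethylsilyl)oxy]-6-(2-hydroxyethylidene)-2,2-dimethylcyclohexan-1-ol | CC1(C)[C@@H](Br)C[C@@H](O[Si](C)(C)C(C)(C)C)/C(=C/CO)[C@H]1O | intermediate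
22 | (2E)-2-[(2R,4S,6R)-4-bromo-6-[(tert-butyldimethylsilyl)oxy]-2-hydroxy-3,3-dimethylcyclohexylidene]ethyl acetate | CC1(C)[C@@H](Br)C[C@@H](O[Si](C)(C)C(C)(C)C)/C(=C/COC(C)=O)[C@H]1O | intermediate
23 | (2Z)-2-[(2S,4S,6R)-4-bromo-6-[(tert-butyldimethylsilyl)oxy]-2-chloro-3,3-dimethylcyclohexylidene]ethyl acetate | CC1(C)[C@@H](Br)C[C@@H](O[Si](C)(C)C(C)(C)C)/C(=C/COC(C)=O)[C@@H]1Cl | intermediate
24 | (2Z)-2-[(2S,4S,6R)-4-bromo-2-chloro-6-hydroxy-3,3-dimethylcyclohexylidene]ethyl acetate | CC1(C)[C@@H](Br)C[C@@H](O)/C(=C/COC(C)=O)[C@@H]1Cl | intermediate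
25 | (2Z)-2-[(2S,4S,6S)-4-bromo-2,6-dichloro-3,3-dimethylcyclohexylidene]ethyl acetate | CC1(C)[C@@H](Br)C[C@H](Cl)/C(=C/COC(C)=O)[C@@H]1Cl | intermediate
26 | (2Z)-2-[(2S,4S,6S)-4-bromo-2,6-dichloro-3,3-dimethylcyclohexylidene]ethan-1-ol | CC1(C)[C@@H](Br)C[C@H](Cl)/C(=C/CO)[C@@H]1Cl | intermediate
27 | (1S,3S,4Z,5S)-1-bromo-4-(2-bromoethylidene)-3,5-dichloro-2,2-dimethylcyclohexane | CC1(C)[C@@H](Br)C[C@H](Cl)/C(=C/CBr)[C@@H]1Cl | target

**Totals**
Total step count: 19. Longest linear sequence: 19 steps (fully linear from 1).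

**Steps most likely to fail and fallbacks**

Step 5 (cyclisation with bromine shift). The triflate could lose HOTf, or the allylsilane could be protodesilylated before ring closure. The fallback sets out from 9 and comes back at 11. CBr4/PPh3 with Et4NBr in CH2Cl2 at −40 °C converts 9, through the same bromonium ion and bromide capture at the tertiary carbon, into the isolable vicinal dibromide (5S)-5,6-dibromo-6-methyl-2-[(trimethylsilyl)methyl]hept-1-ene F1. AgOSO2CF3 with 2,6-di-tert-butyl-4-methylpyridine in CH2Cl2 at −78 °C then abstracts the tertiary bromide, the secondary bromine bridges, and the allylsilane closes the ring to 11. Any material that cyclises during the first operation is already 11.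

Step 15 (chloride at the carbinol next to the quaternary carbon). The displacement is slowed by the neighbouring gem-dimethyl group and may divert to allylic transposition. The fallback sets out from 15 and comes back at 23; chlorine is brought in as an electrophile instead. NaN(SiMe3)2/Me3SiCl in THF at −78 °C gives the silyl enol ether tert-butyl({(1R,5S)-5-bromo-4,4-dimethyl-2-[(trimethylsilyl)oxy]cyclohex-2-en-1-yl}oxy)dimethylsilane F2. N-Chlorosuccinimide in THF at 0 °C adds chlorine axially to give (2R,4S,6R)-4-bromo-6-[(tert-butyldimethylsilyl)oxy]-2-chloro-3,3-dimethylcyclohexan-1-one F3. Intermolecular Horner–Wadsworth–Emmons olefination with triethyl phosphonoacetate (LiCl, DBU, MeCN) gives ethyl (2Z)-2-[(2S,4S,6R)-4-bromo-6-[(tert-butyldimethylsilyl)oxy]-2-chloro-3,3-dimethylcyclohexylidene]acetate F4; here the ester should settle syn to the carbon with the axial chlorine, away from the equatorial silyloxy group (allylic 1,3-strain). iBu2AlH at −78 °C gives (2Z)-2-[(2S,4S,6R)-4-bromo-6-[(tert-butyldimethylsilyl)oxy]-2-chloro-3,3-dimethylcyclohexylidene]ethan-1-ol F5, and lipase/vinyl acetate as in step 14 gives 23.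

Step 3 (enzymatic reduction). The hindered ketone may be a poor substrate, and the tertiary bromide of 5 is sensitive to water. The fallback sets out from 4 and comes back at 6. Corey–Bakshi–Shibata reduction ((S)-2-methyl-oxazaborolidine 10 mol %, BH3·SMe2, THF, −20 °C) gives the same carbinol 5 under anhydrous conditions, lactonised as before to 6. This fallback makes no new compound (F0); the lipase steps 14 and 18 are unchanged.

**Further compounds**
F0 | step 3 | none | none
F1 | step 5 | (5S)-5,6-dibromo-6-methyl-2-[(trimethylsilyl)methyl]hept-1-ene | C[Si](C)(C)CC(=C)CC[C@H](Br)C(C)(C)Br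
F2 | step 15 | tert-butyl({(1R,5S)-5-bromo-4,4-dimethyl-2-[(trimethylsilyl)oxy]cyclohex-2-en-1-yl}oxy)dimethylsilane | CC1(C)[C@@H](Br)C[C@@H](O[Si](C)(C)C(C)(C)C)C(O[Si](C)(C)C)=C1
F3 | step 15 | (2R,4S,6R)-4-bromo-6-[(tert-butyldimethylsilyl)oxy]-2-chloro-3,3-dimethylcyclohexan-1-one | CC1(C)[C@@H](Br)C[C@@H](O[Si](C)(C)C(C)(C)C)C(=O)[C@@H]1Cl
F4 | step 15 | ethyl (2Z)-2-[(2S,4S,6R)-4-bromo-6-[(tert-butyldimethylsilyl)oxy]-2-chloro-3,3-dimethylcyclohexylidene]acetate | CC1(C)[C@@H](Br)C[C@@H](O[Si](C)(C)C(C)(C)C)/C(=C/C(=O)OCC)[C@@H]1Cl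
F5 | step 15 | (2Z)-2-[(2S,4S,6R)-4-bromo-6-[(tert-butyldimethylsilyl)oxy]-2-chloro-3,3-dimethylcyclohexylidene]ethan-1-ol | CC1(C)[C@@H](Br)C[C@@H](O[Si](C)(C)C(C)(C)C)/C(=C/CO)[C@@H]1Cl
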